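The plan rests on one disconnection: the C3 hydroxyl and the C4 carbonyl of the pyranone ring C are neighbouring C–O bonds that map onto the C3=C4 styrenyl double bond of a 2-aryl-2H-chromene fused to the phloroglucinol ring A. A single osmium-catalysed syn-dihydroxylation, steered to the face remote from the C2 aryl ring B, installs both oxygens and fixes C3 relative to C2. C4 is oxidised afterwards, so its configuration is sacrificial. The substrate is the (2S)-flav-3-ene carrying four benzyl ethers and the (R)-1-arylethyl group at C6, built from a symmetric phenol so that ring A poses no regiochemical question.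

Key step: step 10

Remarks on the chemistry
- Every compound from 18 onward carries four O-benzyl groups (O5, O7, O4′ and the phenol of the C6 side chain). The diol 20 is therefore a tetrabenzyl ether, and step 12 must cleave four benzyl ethers.
- C2 of chromene 18 is (S) by the sequence rules but has the same spatial arrangement as C2 (R) of the target, because the descriptor changes once C3 bears oxygen. Likewise C3 is (S) in diol 20 and (R) in ketone 21 without any change in geometry.
- Assumption: in steps 4 and 9 the sense of induction is set by the catalyst alone. The antipode of the P,N ligand (step 4) or of the tartaric acid-derived diol (step 9) that gives the configuration drawn is the one used, and both antipodes are accessible.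
- Only discrete species that persist in the flask are numbered. Fleeting ions (benzopyrylium, oxocarbenium) appear in the Why lines only.

Step 1
Reactants: 1 2',4',6'-trihydroxyacetophenone
Product: 2 1-[2,6-dihydroxy-4-(methoxymethoxy)phenyl]ethan-1-one
Conditions: MOMCl (1.0 equiv), i-Pr2NEt (1.1 equiv), THF, 0 °C
Reagents that add atoms: chloromethyl methyl ether, COCCl
Why: Base-mediated O-alkylation (MOM ether formation) should occur first at O4′, the most acidic hydroxyl and the only one not held in a hydrogen bond to the acetyl carbonyl, when one equivalent of electrophile is used at low temperature.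

Step 2
Reactants: 2 1-[2,6-dihydroxy-4-(methoxymethoxy)phenyl]ethan-1-one
Product: 3 1-[2,6-bis(benzyloxy)-4-(methoxymethoxy)phenyl]ethan-1-one
Conditions: BnBr (2.4 equiv), K2CO3 (3 equiv), Bu4NI (cat.), DMF, 70 °C
Reagents that add atoms: benzyl bromide, BrCc1ccccc1
Why: Williamson ether synthesis; the two chelated ortho-phenols need carbonate in warm DMF, conditions under which O-benzylation dominates and the MOM acetal and the ketone are inert.

Step 3
Reactants: 3 1-[2,6-bis(benzyloxy)-4-(methoxymethoxy)phenyl]ethan-1-one; 4 1-(benzyloxy)-4-bromobenzene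
Product: 7 1,3-bis(benzyloxy)-2-{1-[4-(benzyloxy)phenyl]ethenyl}-5-(methoxymethoxy)benzene, via 4-(benzyloxy)phenylmagnesium bromide 5 (not isolated), via tertiary diarylethanol 6 (not isolated)
Conditions: 4, Mg, THF, 50 °C; then 3, LaCl3·2LiCl (1 equiv), THF, 0 °C → rt; aq. NH4Cl; crude 6, PPTS (cat.), toluene, 60 °C
Reagents that add atoms: none
Why: Grignard 1,2-addition, with the lanthanum salt suppressing enolisation of the hindered di-ortho-substituted ketone, followed by acid-catalysed E1 dehydration of the tertiary bis-benzylic alcohol, which can only give the 1,1-diarylethene.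

Step 4
Reactants: 7 1,3-bis(benzyloxy)-2-{1-[4-(benzyloxy)phenyl]ethenyl}-5-(methoxymethoxy)benzene
Product: 8 1,3-bis(benzyloxy)-2-{(1R)-1-[4-(benzyloxy)phenyl]ethyl}-5-(methoxymethoxy)benzene
Conditions: [Ir(cod)(L*)]BArF (1 mol%, L* = chiral phosphite–oxazoline P,N ligand), H2 (50 bar), CH2Cl2, rt
Reagents that add atoms: none
Why: Iridium–P,N-catalysed asymmetric hydrogenation of an unfunctionalised 1,1-diarylethene: the 2,6-dibenzyloxy ring is forced out of the alkene plane while the para-substituted ring stays coplanar, and this steric contrast lets the chiral pocket deliver H2 to one enantioface and set the (R) benzylic centre, the homogeneous catalyst leaving the benzyl ethers intact.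

Step 5
Reactants: 8 1,3-bis(benzyloxy)-2-{(1R)-1-[4-(benzyloxy)phenyl]ethyl}-5-(methoxymethoxy)benzene
Product: 9 3,5-bis(benzyloxy)-4-{(1R)-1-[4-(benzyloxy)phenyl]ethyl}phenol
Conditions: 3 M aq. HCl, MeOH/THF, 50 °C
Reagents that add atoms: none
Why: Acid-catalysed acetal cleavage (MOM removal) frees the single phenol, whereas benzyl ethers and the saturated diarylmethine centre are inert to dilute acid.

Step 6
Reactants: 9 3,5-bis(benzyloxy)-4-{(1R)-1-[4-(benzyloxy)phenyl]ethyl}phenol
Product: 10 4,6-bis(benzyloxy)-5-{(1R)-1-[4-(benzyloxy)phenyl]ethyl}-2-hydroxybenzaldehyde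
Conditions: MgCl2, Et3N, (CH2O)n, MeCN, reflux; 1 M HCl work-up
Reagents that add atoms: paraformaldehyde (as formaldehyde), C=O
Why: Magnesium-mediated ortho-formylation of a phenol (Casnati–Skattebøl): the magnesium phenoxide delivers formaldehyde to an ortho carbon and a second formaldehyde oxidises the benzylic alkoxide, and because C2 and C6 are equivalent and C4 is blocked only one salicylaldehyde can result.

Step 7
Reactants: 10 4,6-bis(benzyloxy)-5-{(1R)-1-[4-(benzyloxy)phenyl]ethyl}-2-hydroxybenzaldehyde; 11 ethyl (triphenylphosphoranylidene)acetate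
Product: 13 5,7-bis(benzyloxy)-6-{(1R)-1-[4-(benzyloxy)phenyl]ethyl}-2H-chromen-2-one, via ethyl (E)-2-hydroxycinnamate 12 (not isolated)
Conditions: PhNEt2, reflux (ca. 215 °C)
Reagents that add atoms: none
Why: Wittig olefination with a stabilised ylide, thermal E-to-Z isomerisation and lactonisation in one pot, the classical coumarin synthesis from salicylaldehydes, under which benzyl ethers and the benzylic stereocentre are thermally inert.

Step 8
Reactants: 13 5,7-bis(benzyloxy)-6-{(1R)-1-[4-(benzyloxy)phenyl]ethyl}-2H-chromen-2-one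
Product: 15 5,7-bis(benzyloxy)-6-{(1R)-1-[4-(benzyloxy)phenyl]ethyl}-2-ethoxy-2H-chromene (both C2 epimers), via 2H-chromen-2-ol lactol 14 (not isolated)
Conditions: DIBAL-H (1.1 equiv), CH2Cl2, −78 °C; Rochelle salt; then EtOH, PPTS (cat.), 4 Å MS, rt
Reagents that add atoms: ethanol, CCO
Why: Partial DIBAL-H reduction of the lactone to the lactol, then acid-catalysed acetalisation through the 5,7-dialkoxy-stabilised benzopyrylium ion, which ethanol captures at C2; the configuration of the acetal carbon is of no consequence because it is ionised again in step 9.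

Step 9
Reactants: 15 5,7-bis(benzyloxy)-6-{(1R)-1-[4-(benzyloxy)phenyl]ethyl}-2-ethoxy-2H-chromene; 16 4-(benzyloxy)phenylboronic acid
Product: 18 (2S)-5,7-bis(benzyloxy)-2-[4-(benzyloxy)phenyl]-6-{(1R)-1-[4-(benzyloxy)phenyl]ethyl}-2H-chromene, via diethyl arylboronate 17 (not isolated)
Conditions: 16, EtOH, toluene, azeotropic removal of water; then 15, tartaric acid-derived bis-amide diol (10 mol%), Yb(OTf)3 (5 mol%), EtOAc, −20 °C, dark
Reagents that add atoms: none
Why: Enantioselective boronate addition to a chromene acetal under chiral diol/Lewis acid catalysis: the lanthanide triflate ionises the acetal to the benzopyrylium ion, the chiral diol exchanges onto boron, and the resulting boronate transfers the electron-rich aryl group to C2 on one enantioface to set the (2S) centre, independently of the remote side-chain centre.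

Step 10
Reactants: 18 (2S)-5,7-bis(benzyloxy)-2-[4-(benzyloxy)phenyl]-6-{(1R)-1-[4-(benzyloxy)phenyl]ethyl}-2H-chromene
Product: 20 (2R,3S,4S)-5,7-bis(benzyloxy)-2-[4-(benzyloxy)phenyl]-6-{(1R)-1-[4-(benzyloxy)phenyl]ethyl}-3,4-dihydro-2H-chromene-3,4-diol (2,3-trans-3,4-cis), via cyclic osmate ester 19 (not isolated)
Conditions: K2OsO4·2H2O (3 mol%), NMO (1.5 equiv), THF/t-BuOH/H2O, 0 °C → rt, dark; aq. Na2SO3; Et3N-deactivated silica
Reagents that add atoms: osmium tetroxide (formed from the osmate, catalytic oxygen carrier), O=[Os](=O)(=O)=O; N-methylmorpholine N-oxide, C[N+]1([O-])CCOCC1; water, O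
Why: Osmium tetroxide adds across C3=C4 in a concerted [3+2] cycloaddition to give the osmate ester 19, which is hydrolysed while the N-oxide returns osmium to the +8 state. The closest known reaction is the osmium tetroxide hydroxylation of flav-3-enes, which gives 2,3-trans-3,4-cis-flavan-3,4-diols. No ring of the product is closed; two C–O bonds are formed on the same face. C3 is controlled by the C2 aryl ring, which projects over one face of the nearly flat pyran ring so that the reagent approaches from the other side and places O3 trans to that aryl group; C4 follows from the suprafacial delivery and is removed in step 11. The step needs π-facial selectivity, secured by the allylic aryl substituent, and chemoselectivity for the only alkene, secured by the inertness of benzyl ethers and arenes to osmium; no chiral ligand is added, because its preference on cis-disubstituted cyclic styrenes is modest and could oppose the substrate bias.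

Step 11
Reactants: 20 (2R,3S,4S)-5,7-bis(benzyloxy)-2-[4-(benzyloxy)phenyl]-6-{(1R)-1-[4-(benzyloxy)phenyl]ethyl}-3,4-dihydro-2H-chromene-3,4-diol
Product: 21 (2R,3R)-5,7-bis(benzyloxy)-2-[4-(benzyloxy)phenyl]-6-{(1R)-1-[4-(benzyloxy)phenyl]ethyl}-3-hydroxy-2,3-dihydro-4H-chromen-4-one
Conditions: DDQ (1.1 equiv), CH2Cl2, 0 °C → rt; aq. NaHCO3 work-up
Reagents that add atoms: none
Why: Quinone dehydrogenation of a benzylic alcohol by hydride abstraction: the C4–H bond, activated by its geminal hydroxyl and by the ortho/para donors O1, O5 and O7, is by far the best hydride donor, the C3 carbinol is not benzylic, and the side-chain methine C–H lies in the plane of its di-ortho-substituted ring and so gains little benzylic activation, which leaves C2 and C3 untouched.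

Step 12
Reactants: 21 (2R,3R)-5,7-bis(benzyloxy)-2-[4-(benzyloxy)phenyl]-6-{(1R)-1-[4-(benzyloxy)phenyl]ethyl}-3-hydroxy-2,3-dihydro-4H-chromen-4-one
Product: 22 (2R,3R)-3,5,7-trihydroxy-2-(4-hydroxyphenyl)-6-[(1R)-1-(4-hydroxyphenyl)ethyl]-2,3-dihydro-4H-chromen-4-one (CNP0379731.1)
Conditions: H2 (1 atm), 10% Pd/C, EtOAc/MeOH, rt
Reagents that add atoms: none
Why: Palladium-catalysed hydrogenolysis cleaves the four aryl benzyl ethers under neutral conditions, which avoid base-induced epimerisation or ring opening of the trans-dihydroflavonol, and the hydrogen-bonded C4 ketone and the diarylmethine centre are not reduced at ambient pressure.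

Compound list
1 | 2',4',6'-trihydroxyacetophenone | CC(=O)c1c(O)cc(O)cc1O | starting material
2 | 1-[2,6-dihydroxy-4-(methoxymethoxy)phenyl]ethan-1-one | CC(=O)c1c(O)cc(OCOC)cc1O | intermediate
3 | 1-[2,6-bis(benzyloxy)-4-(methoxymethoxy)phenyl]ethan-1-one | CC(=O)c1c(OCc2ccccc2)cc(OCOC)cc1OCc1ccccc1 | intermediate
4 | 1-(benzyloxy)-4-bromobenzene | Brc1ccc(OCc2ccccc2)cc1 | starting material
5 | [4-(benzyloxy)phenyl]magnesium bromide | Br[Mg]c1ccc(OCc2ccccc2)cc1 | intermediate (not isolated)
6 | 1-[2,6-bis(benzyloxy)-4-(methoxymethoxy)phenyl]-1-[4-(benzyloxy)phenyl]ethan-1-ol (racemic) | CC(O)(c1ccc(OCc2ccccc2)cc1)c1c(OCc2ccccc2)cc(OCOC)cc1OCc1ccccc1 | intermediate (not isolated)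
7 | 1,3-bis(benzyloxy)-2-{1-[4-(benzyloxy)phenyl]ethenyl}-5-(methoxymethoxy)benzene | C=C(c1ccc(OCc2ccccc2)cc1)c1c(OCc2ccccc2)cc(OCOC)cc1OCc1ccccc1 | intermediate
8 | 1,3-bis(benzyloxy)-2-{(1R)-1-[4-(benzyloxy)phenyl]ethyl}-5-(methoxymethoxy)benzene | C[C@H](c1ccc(OCc2ccccc2)cc1)c1c(OCc2ccccc2)cc(OCOC)cc1OCc1ccccc1 | intermediate
9 | 3,5-bis(benzyloxy)-4-{(1R)-1-[4-(benzyloxy)phenyl]ethyl}phenol | C[C@H](c1ccc(OCc2ccccc2)cc1)c1c(OCc2ccccc2)cc(O)cc1OCc1ccccc1 | intermediate
10 | 4,6-bis(benzyloxy)-5-{(1R)-1-[4-(benzyloxy)phenyl]ethyl}-2-hydroxybenzaldehyde | C[C@H](c1ccc(OCc2ccccc2)cc1)c1c(OCc2ccccc2)cc(O)c(C=O)c1OCc1ccccc1 | intermediate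
11 | ethyl (triphenylphosphoranylidene)acetate | CCOC(=O)C=P(c1ccccc1)(c1ccccc1)c1ccccc1 | starting material
12 | ethyl (2E)-3-[4,6-bis(benzyloxy)-5-{(1R)-1-[4-(benzyloxy)phenyl]ethyl}-2-hydroxyphenyl]prop-2-enoate | C[C@H](c1ccc(OCc2ccccc2)cc1)c1c(OCc2ccccc2)cc(O)c(/C=C/C(=O)OCC)c1OCc1ccccc1 | intermediate (not isolated)
13 | 5,7-bis(benzyloxy)-6-{(1R)-1-[4-(benzyloxy)phenyl]ethyl}-2H-chromen-2-one | C[C@H](c1ccc(OCc2ccccc2)cc1)c1c(OCc2ccccc2)cc2c(c1OCc1ccccc1)C=CC(=O)O2 | intermediate
14 | 5,7-bis(benzyloxy)-6-{(1R)-1-[4-(benzyloxy)phenyl]ethyl}-2H-chromen-2-ol (C2 epimers) | C[C@H](c1ccc(OCc2ccccc2)cc1)c1c(OCc2ccccc2)cc2c(c1OCc1ccccc1)C=CC(O)O2 | intermediate (not isolated)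
15 | 5,7-bis(benzyloxy)-6-{(1R)-1-[4-(benzyloxy)phenyl]ethyl}-2-ethoxy-2H-chromene (C2 epimers) | C[C@H](c1ccc(OCc2ccccc2)cc1)c1c(OCc2ccccc2)cc2c(c1OCc1ccccc1)C=CC(OCC)O2 | intermediate
16 | 4-(benzyloxy)phenylboronic acid | OB(O)c1ccc(OCc2ccccc2)cc1 | starting material
17 | diethyl [4-(benzyloxy)phenyl]boronate | CCOB(OCC)c1ccc(OCc2ccccc2)cc1 | intermediate (not isolated)
18 | (2S)-5,7-bis(benzyloxy)-2-[4-(benzyloxy)phenyl]-6-{(1R)-1-[4-(benzyloxy)phenyl]ethyl}-2H-chromene | C[C@H](c1ccc(OCc2ccccc2)cc1)c1c(OCc2ccccc2)cc2c(c1OCc1ccccc1)C=C[C@@H](c1ccc(OCc3ccccc3)cc1)O2 | intermediate (key-step substrate)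
19 | cyclic dioxo-osmium(VI) 3,4-diolate of 20 (both oxygens anti to the C2 aryl) | C[C@H](c1ccc(OCc2ccccc2)cc1)c1c(OCc2ccccc2)cc2c(c1OCc1ccccc1)[C@@H]3O[Os](=O)(=O)O[C@@H]3[C@@H](c1ccc(OCc3ccccc3)cc1)O2 | intermediate (not isolated)
20 | (2R,3S,4S)-5,7-bis(benzyloxy)-2-[4-(benzyloxy)phenyl]-6-{(1R)-1-[4-(benzyloxy)phenyl]ethyl}-3,4-dihydro-2H-chromene-3,4-diol | C[C@H](c1ccc(OCc2ccccc2)cc1)c1c(OCc2ccccc2)cc2c(c1OCc1ccccc1)[C@H](O)[C@H](O)[C@@H](c1ccc(OCc3ccccc3)cc1)O2 | intermediate (key-step product)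
21 | (2R,3R)-5,7-bis(benzyloxy)-2-[4-(benzyloxy)phenyl]-6-{(1R)-1-[4-(benzyloxy)phenyl]ethyl}-3-hydroxy-2,3-dihydro-4H-chromen-4-one | C[C@H](c1ccc(OCc2ccccc2)cc1)c1c(OCc2ccccc2)cc2c(c1OCc1ccccc1)C(=O)[C@H](O)[C@@H](c1ccc(OCc3ccccc3)cc1)O2 | intermediate
22 | (2R,3R)-3,5,7-trihydroxy-2-(4-hydroxyphenyl)-6-[(1R)-1-(4-hydroxyphenyl)ethyl]-2,3-dihydro-4H-chromen-4-one | C[C@H](c1ccc(O)cc1)c1c(O)cc2c(c1O)C(=O)[C@H](O)[C@@H](c1ccc(O)cc1)O2 | target

Total step count: 12.
Longest linear sequence: 12 steps (1 → 22); compounds 4, 11 and 16 are purchased and enter in one step each.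

Steps most likely to fail

1. Step 9 (enantioselective C2 arylation). What may go wrong: sluggish aryl transfer to the strongly donor-stabilised benzopyrylium ion, incomplete enantiofacial control, or Lewis acid-promoted reversible opening of the C2–O1 bond that erodes the new centre. The fallback sets out from 10 and comes back at 18; it builds C2 by conjugate addition to a chromone instead. Excess ethynylmagnesium bromide (THF, 0 °C) should convert salicylaldehyde 10 into the propargylic alcohol F1. Manganese dioxide (CH2Cl2) oxidises it to the ynone F2, which closes by amine-catalysed 6-endo oxa-Michael addition (Et2NH, EtOH) to the chromone F3. Palladium/pyridine–oxazoline-catalysed asymmetric conjugate addition of boronic acid 16 (Pd(OCOCF3)2, t-BuPyOx, NH4PF6, H2O, ClCH2CH2Cl, 60 °C) then sets C2 in the (2S)-flavanone F4. NaBH4 (THF/EtOH, 0 °C) gives the flavan-4-ol F5, and acid-catalysed dehydration (PPTS, toluene, 60 °C) delivers 18.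

2. Step 4 (asymmetric hydrogenation). What may go wrong: insufficient discrimination between the two aryl groups by the catalyst pocket, or acid-promoted dimerisation of the electron-rich alkene by iridium hydrides. The fallback sets out from 2 and comes back at 8; it replaces steric discrimination by hydroxyl-directed hydrogenation. Mono-benzylation of 2 (BnBr 1.05 equiv, K2CO3, acetone, reflux) should stop at the mono-benzyl ketone F6, because the remaining phenol is chelated to the carbonyl. After deprotonation with i-PrMgCl, addition of Grignard reagent 5 with LaCl3·2LiCl gives the carbinol F7, which is dehydrated (PPTS, toluene) to the vinylphenol F8. Rhodium(I)/chiral bisphosphine hydrogenation ([Rh(nbd)2]BF4, Josiphos-type ligand, H2, MeOH), in which the ortho-phenol binds the metal and fixes the alkene face, should give the (R)-configured phenol F9. Benzylation (BnBr, K2CO3, DMF) then returns 8.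

3. Step 10 (key dihydroxylation). What may go wrong: attack on the wrong π-face, which erodes the C2/C3 trans relationship, or ionisation of the very labile C4 hydroxyl during osmate hydrolysis and work-up. The fallback sets out from 18 and comes back at 21; it introduces the two oxygens separately. Hydroboration–oxidation (BH3·SMe2, THF, 0 °C; then NaOH, H2O2) places boron on C3, the non-benzylic carbon of the electron-rich styrene, anti to the C2 aryl, and should give the 2,3-trans-flavan-3-ol F10. DDQ in wet CH2Cl2 then abstracts hydride from C4, water captures the cation to give the C4-epimeric 3,4-diols F11 (one epimer is 20), and a second equivalent of DDQ oxidises these to ketone 21.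

Further compounds
F1 | step 9 | 1-[4,6-bis(benzyloxy)-5-{(1R)-1-[4-(benzyloxy)phenyl]ethyl}-2-hydroxyphenyl]prop-2-yn-1-ol (carbinol epimers) | C[C@H](c1ccc(OCc2ccccc2)cc1)c1c(OCc2ccccc2)cc(O)c(C(O)C#C)c1OCc1ccccc1
F2 | step 9 | 1-[4,6-bis(benzyloxy)-5-{(1R)-1-[4-(benzyloxy)phenyl]ethyl}-2-hydroxyphenyl]prop-2-yn-1-one | C[C@H](c1ccc(OCc2ccccc2)cc1)c1c(OCc2ccccc2)cc(O)c(C(=O)C#C)c1OCc1ccccc1
F3 | step 9 | 5,7-bis(benzyloxy)-6-{(1R)-1-[4-(benzyloxy)phenyl]ethyl}-4H-chromen-4-one | C[C@H](c1ccc(OCc2ccccc2)cc1)c1c(OCc2ccccc2)cc2c(c1OCc1ccccc1)C(=O)C=CO2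
F4 | step 9 | (2S)-5,7-bis(benzyloxy)-2-[4-(benzyloxy)phenyl]-6-{(1R)-1-[4-(benzyloxy)phenyl]ethyl}-2,3-dihydro-4H-chromen-4-one | C[C@H](c1ccc(OCc2ccccc2)cc1)c1c(OCc2ccccc2)cc2c(c1OCc1ccccc1)C(=O)C[C@@H](c1ccc(OCc3ccccc3)cc1)O2
F5 | step 9 | (2S)-5,7-bis(benzyloxy)-2-[4-(benzyloxy)phenyl]-6-{(1R)-1-[4-(benzyloxy)phenyl]ethyl}-3,4-dihydro-2H-chromen-4-ol (C4 epimers) | C[C@H](c1ccc(OCc2ccccc2)cc1)c1c(OCc2ccccc2)cc2c(c1OCc1ccccc1)C(O)C[C@@H](c1ccc(OCc3ccccc3)cc1)O2
F6 | step 4 | 1-[2-(benzyloxy)-6-hydroxy-4-(methoxymethoxy)phenyl]ethan-1-one | CC(=O)c1c(O)cc(OCOC)cc1OCc1ccccc1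
F7 | step 4 | 3-(benzyloxy)-2-{1-[4-(benzyloxy)phenyl]-1-hydroxyethyl}-5-(methoxymethoxy)phenol (racemic) | CC(O)(c1ccc(OCc2ccccc2)cc1)c1c(O)cc(OCOC)cc1OCc1ccccc1
F8 | step 4 | 3-(benzyloxy)-2-{1-[4-(benzyloxy)phenyl]ethenyl}-5-(methoxymethoxy)phenol | C=C(c1ccc(OCc2ccccc2)cc1)c1c(O)cc(OCOC)cc1OCc1ccccc1
F9 | step 4 | 3-(benzyloxy)-2-{(1R)-1-[4-(benzyloxy)phenyl]ethyl}-5-(methoxymethoxy)phenol | C[C@H](c1ccc(OCc2ccccc2)cc1)c1c(O)cc(OCOC)cc1OCc1ccccc1
F10 | step 10 | (2R,3S)-5,7-bis(benzyloxy)-2-[4-(benzyloxy)phenyl]-6-{(1R)-1-[4-(benzyloxy)phenyl]ethyl}-3,4-dihydro-2H-chromen-3-ol | C[C@H](c1ccc(OCc2ccccc2)cc1)c1c(OCc2ccccc2)cc2c(c1OCc1ccccc1)C[C@H](O)[C@@H](c1ccc(OCc3ccccc3)cc1)O2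
F11 | step 10 | (2R,3S)-5,7-bis(benzyloxy)-2-[4-(benzyloxy)phenyl]-6-{(1R)-1-[4-(benzyloxy)phenyl]ethyl}-3,4-dihydro-2H-chromene-3,4-diol (C4 epimers) | C[C@H](c1ccc(OCc2ccccc2)cc1)c1c(OCc2ccccc2)cc2c(c1OCc1ccccc1)C(O)[C@H](O)[C@@H](c1ccc(OCc3ccccc3)cc1)O2
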